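The earlier runs and the new flask are simulated with made-up constants; scatter was added.

Slowness is the first thing to read in the autumn run, which is this very flask followed so far: the links come quickly, then hardly at all, and yet plenty of first end groups stay in the flask.

| flask | first end groups | second end groups | third end groups | remark | time |
|---|---|---|---|---|---|
| autumn | 0.020 M | 0.95 equiv | 0.50 equiv | the very flask that is asked about, followed so far |  |
| winter | 0.020 M | 1.9 equiv | 0.50 equiv | run made earlier |  |
| flask | 0.020 M | 0.950 equiv | 0.500 equiv |  | 20 h |

autumn run (percent of the first end groups charged)

| time / h | links / % | first end groups / % |
|---|---|---|
| 1.00 | 24.4 | 77.3 |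
| 2.00 | 29.0 | 70.5 |
| 3.00 | 31.6 | 67.2 |
| 6.00 | 33.6 | 66.6 |
| 12.0 | 33.9 | 66.5 |

winter run (percent of the first end groups charged)

| time / min | links / % | first end groups / % |
|---|---|---|
| 25.0 | 29.5 | 69.9 |
| 50.0 | 42.4 | 56.8 |
| 80.0 | 52.0 | 47.7 |
| 90.0 | 55.3 | 45.1 |
| 120 | 60.2 | 38.9 |

(each reading ± 1 percentage point)

- green: at 20 h take out 90% of the links then present, then wait 20 h
- ochre: at 20 h add second end groups, 50.0% of the amount charged, then wait 20 h
- grey: at 20 h add first end groups, 50.0% of the amount charged, then wait 20 h
- teal: change nothing and wait 20 h more

- removed links is counted in
- the earlier runs were read with a standard deviation of 1 percentage point
- what may be going on: second end groups -> decomposed reagent; first end groups + second end groups -> links; second end groups + third end groups -> links of the second sort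
- additions bring no volume worth counting

1. links, in percent of the first end groups first charged, at 20 h
2. the option that brings most further links ("none" if no option brings more than 2 percentage points) (green / ochre / grey / teal / none)
3. links present, with what was taken out counted in, in percent of the first end groups first charged, after green
4. links present, with what was taken out counted in, in percent of the first end groups first charged, after teal

In the first instants the second end groups stand at full charge and can go to links, to links of the second sort or to decomposed reagent; by 1.00 h the autumn run reads 24.4% links. In the middle the pace sags: from 3.00 h to 6.00 h links gain 2 percentage points, and from then to 12.0 h they gain 0.3 points. At 12.0 h the autumn run still reads first end groups at 66.5%, and with links they add up to 100%. So the stall points to a lost partner, the second end groups, as the likely limiting reagent. The winter run agrees: with 1.9 equiv it reaches 60.2% links at 120 min, more than the autumn plateau.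

Divide the rate of link formation by the rate at which second end groups disappear, and time drops out. What stays is a selectivity, and over a whole run it is the link share, the links made per second end group charged: 35.7% from the autumn end reading.

My own reckoning follows. If the partner is lost, waiting, taking links out or adding first end groups brings this flask nothing, so links stay near the plateau at 20 h. The ochre dose, at that share, gives 17 points.

The forecast says 34% (range 33.2% to 34.9%), 34% after green, 34% after teal, and ochre as best: “Only fresh second end groups help, giving roughly +25 points.” On the size of that gain the two differ: 17 points in my reckoning, 25 in the forecast.

The flask gives 33.5% at 20 h, and ochre is best, bringing 22 points; green ends at 33.5% and teal at 33.5%. At 20.0 h the free second end groups stand at 0% of their charge, while first end groups stand at 66.5%. A cheap way to the forecast's answers was the autumn end reading of 33.9%, held as the plateau. The ochre dose turned 46.6% of itself into links, more than the link share.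

    second end groups → decomposed reagent (k = 7.70 × 10⁻⁵ s⁻¹)
    first end groups + second end groups → links (k = 0.00820 M⁻¹ s⁻¹)
    second end groups + third end groups → links of the second sort (k = 0.0380 M⁻¹ s⁻¹)

Take one more flask, like this one but with 1.60 equiv of second end groups: the link share gives 57.1% links. The computed flask gives 63.3% at 20 h, with 37% of its first end groups still free.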